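**Retrosynthetic overview**

Locants: the γ-lactone ring is C9(=O)–O–C7'(Ar2)–C3a–C6a and the oxolane ring is C7(Ar1)–O–C9'H2–C3a–C6a. Ar1 is 4-hydroxy-3-methoxyphenyl and Ar2 is 4-hydroxy-3,5-dimethoxyphenyl.
Feature used: in the lactone ring the carboxyl carbon C9 (on C6a) and the donor aryl (on C7') sit 1,3 to each other across C3a, and C6a also bears the benzylic carbon C7. Undoing O–C7' and joining C6a to C7' gives a push–pull cyclopropane C6a–C3a–C7' in which C7 is a cyclopropylcarbinyl position.
Disconnections: (i) the two ArO–Bn bonds; (ii) O–C7', O–C7 and H–C6a in one acid cascade, back to a cyclopropane diol tert-butyl ester; (iii) C7–Ar1, by aryl Grignard addition to a cyclopropane-fused lactol; (iv) C6a–C7' and C6a–C3a, by organocatalytic Michael-initiated ring closure of the O-benzyl syringyl enal with di-tert-butyl bromomalonate.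
Ring order: the cyclopropane comes first, followed by an auxiliary γ-lactone fused to it (it singles out one ester and is later reduced and opened). The oxolane and the final γ-lactone then form together as the cyclopropane is consumed. C3a, set in the cyclopropanation, steers C7', C7 and C6a.

Key step: step 10

Abbreviations in names: ArS = 4-(benzyloxy)-3,5-dimethoxyphenyl; ArG = 4-(benzyloxy)-3-methoxyphenyl.
Assumption: the (S)-diarylprolinol silyl ether is taken to shield the syringyl enal in the same sense as cinnamaldehyde itself. The absolute configuration is to be checked on the cyclopropane-fused lactone, and the (R)-catalyst is used if the sense proves opposite.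

Step 1
Reactants: 1 syringaldehyde
Product: 2 4-(benzyloxy)-3,5-dimethoxybenzaldehyde
Conditions: BnBr, K2CO3, DMF, 60 °C
Reagents that add atoms: benzyl bromide, BrCc1ccccc1
Why: Williamson ether synthesis on the acidic para-formyl phenol, which masks the phenol against base, hydride and aryl metal while keeping the ring a good donor for step 10.

Step 2
Reactants: 2 4-(benzyloxy)-3,5-dimethoxybenzaldehyde
Product: 4 (E)-3-ArS-prop-2-enal, via styryl dioxolane 3 (not isolated)
Conditions: (1,3-dioxolan-2-ylmethyl)PPh3Br, t-BuOK, THF, 0 °C to rt; then 1 M HCl, THF, rt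
Reagents that add atoms: (1,3-dioxolan-2-ylmethyl)triphenylphosphonium bromide, [Br-].C1COC(C[P+](c2ccccc2)(c2ccccc2)c2ccccc2)O1; water, O
Why: Wittig two-carbon homologation with a masked formylmethylide followed by acetal hydrolysis, in which the acid also equilibrates the E/Z mixture to the conjugated E-enal.

Step 3
Reactants: 5 di-tert-butyl malonate
Product: 6 di-tert-butyl 2-bromomalonate
Conditions: CBr4 (1.0 equiv), DBU, THF, −78 °C to 0 °C
Reagents that add atoms: carbon tetrabromide, BrC(Br)(Br)Br
Why: Halophilic bromination of the malonate enolate by CBr4, run without acid so that the tert-butyl esters survive and with one equivalent of bromine donor in the cold to hold it at the monobromide.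

Step 4
Reactants: 4 (E)-3-ArS-prop-2-enal; 6 di-tert-butyl 2-bromomalonate
Product: 7 di-tert-butyl (2S,3R)-2-ArS-3-formylcyclopropane-1,1-dicarboxylate (ArS and CHO trans)
Conditions: (S)-α,α-diphenylprolinol TMS ether (20 mol%), 2,6-lutidine (1.1 equiv), 6 (1.2 equiv), CH2Cl2, 0 °C to rt
Reagents that add atoms: none
Why: Iminium–enamine Michael-initiated ring closure in which the bromomalonate anion adds to the open Si face of C-β (C7') of the E-iminium ion, opposite the CPh2(OTMS) group, and the enamine then displaces bromide 3-exo-tet with formyl trans to aryl, which sets C3a (R) and, for the time being, C7' (S).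

Step 5
Reactants: 7 di-tert-butyl (2S,3R)-2-ArS-3-formylcyclopropane-1,1-dicarboxylate
Product: 8 di-tert-butyl (2S,3R)-2-ArS-3-(hydroxymethyl)cyclopropane-1,1-dicarboxylate
Conditions: NaBH4, THF–MeOH, −20 °C to 0 °C
Reagents that add atoms: none
Why: Chemoselective borohydride reduction of the aldehyde, which leaves the hindered tert-butyl esters, the cyclopropane and both stereocentres untouched.

Step 6
Reactants: 8 di-tert-butyl (2S,3R)-2-ArS-3-(hydroxymethyl)cyclopropane-1,1-dicarboxylate
Product: 9 tert-butyl (1R,5R,6S)-6-ArS-2-oxo-3-oxabicyclo[3.1.0]hexane-1-carboxylate (ArS trans to C4H2 and cis to the ester)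
Conditions: t-BuOK (0.15 equiv), THF, 0 °C to rt
Reagents that add atoms: none
Why: Alkoxide-catalysed intramolecular transesterification (lactonisation) that can reach only the ester cis to CH2OH, so the two esters are told apart, C6a becomes a defined quaternary centre and the surviving ester stands cis to the aryl group.

Step 7
Reactants: 9 tert-butyl (1R,5R,6S)-6-ArS-2-oxo-3-oxabicyclo[3.1.0]hexane-1-carboxylate
Product: 10 tert-butyl (1R,5R,6S)-6-ArS-2-hydroxy-3-oxabicyclo[3.1.0]hexane-1-carboxylate (anomer mixture)
Conditions: DIBAL-H (1.1 equiv), CH2Cl2, −78 °C; aq Rochelle salt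
Reagents that add atoms: none
Why: Partial lactone-to-lactol reduction, in which the strained and less shielded lactone carbonyl takes hydride faster than the tert-butyl ester and the aluminium hemiacetal holds at −78 °C; the new anomeric centre is a mixture of no consequence.

Step 8
Reactants: 11 4-bromo-2-methoxyphenol
Product: 12 1-(benzyloxy)-4-bromo-2-methoxybenzene
Conditions: BnBr, K2CO3, acetone, reflux
Reagents that add atoms: benzyl bromide, BrCc1ccccc1
Why: Williamson ether synthesis that removes the acidic proton before the aryl metal is made.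

Step 9
Reactants: 10 tert-butyl (1R,5R,6S)-6-ArS-2-hydroxy-3-oxabicyclo[3.1.0]hexane-1-carboxylate; 12 1-(benzyloxy)-4-bromo-2-methoxybenzene
Product: 15 tert-butyl (1R,2S,3R)-2-ArS-1-[ArG(hydroxy)methyl]-3-(hydroxymethyl)cyclopropane-1-carboxylate (both C7 carbinol epimers), via arylmagnesium bromide 13 (not isolated), via open hydroxy aldehyde 14 (not isolated)
Conditions: 12 (2.5 equiv), Mg, cat. I2, THF, reflux; then 10, THF, 0 °C to rt; aq NH4Cl
Reagents that add atoms: none
Why: Grignard addition to a lactol, in which the first equivalent deprotonates 10, ring–chain tautomerism exposes the non-enolisable aldehyde, the second equivalent adds 1,2 and the tert-butyl ester is too hindered to react; the C7 carbinol may form as a mixture because C7 is ionised in step 10.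

Step 10
Reactants: 15 tert-butyl (1R,2S,3R)-2-ArS-1-[ArG(hydroxy)methyl]-3-(hydroxymethyl)cyclopropane-1-carboxylate
Product: 18 (3S,3aR,6S,6aS)-3-ArS-6-ArG-tetrahydro-1H,3H-furo[3,4-c]furan-1-one (exo,exo cis-fused dibenzyl ether of the target), via oxolane-fused cyclopropane 16 (not isolated), via E-arylidene lactone 17 (not isolated)
Conditions: TFA (10 equiv), CH2Cl2 (0.02 M), 0 °C; cold aq NaHCO3 as soon as conversion is complete
Reagents that add atoms: none
Why: Proposed new method: TFA ionises the C7 carbinol of either epimer to a p-benzyloxybenzyl cation that is also cyclopropylcarbinyl; the cis CH2OH traps it reversibly as oxolane 16, and the productive exit is heterolysis of the strained C6a–C7' bond (from the cation, or from ester-protonated 16 in the push–pull sense), which moves the charge to C7' next to the trialkoxyphenyl ring. The carbonyl oxygen of the tert-butyl ester on C6a takes the C7' cation; where C7 is still sp2 the resulting alkoxy-oxolanylium ion is conjugated through C6a=C7 with Ar1 like an O-alkylated p-quinone methide, so the C9' hydroxyl adds to C7, C6a is protonated and isobutene leaves, and if isobutene leaves first the neutral lactone 17 re-enters by O-protonation, so that all lines end at 18. Closest known reaction types are the acid opening of 1-(1-hydroxyalkyl)cyclopropanecarboxylates to α-alkylidene-γ-butyrolactones (cyclopropylcarbinyl-to-homoallyl shift), the acid ring expansion of 2-arylcyclopropanecarboxylates to γ-aryl-γ-butyrolactones and the acid cyclisation of α-(hydroxybenzyl)-β-(hydroxymethyl) lactones, but their coupling in one operation on one substrate has not been shown. Modes of closure: the γ-lactone closes 5-exo-trig (O on C7', the quinoid C7'=C(aryl) bond lying outside the ring), and the oxolane closes 5-exo-trig on the C7 cation of 15 or, from the arylidene cation, 5-exo with respect to the quinoid C7=C(aryl) bond though 5-endo with respect to C6a=C7. Stereocontrol: C3a is not touched; at C7' the oxygen arrives on the face that C6a has just left (net insertion of C(=O)O with retention), which is also the face that keeps Ar2 trans to C9' and hence exo; at C7 the short C3a–C9' tether lets oxygen reach one face only, and with Ar1 turned outwards (bisected cation) or E (arylidene cation) this places Ar1 cis to H-3a and hence exo; C6a takes its proton on the convex face because only the cis-fused 5,5-system can exist. The step needs O-capture at C7' to outrun Friedel–Crafts attack by Ar1 and needs the benzylic centres not to equilibrate: the geminal ester is the nearest nucleophile and its capture is made irreversible by loss of isobutene, the ester is trans to CH2OH so no other lactone can form, C6a stays quaternary until the end so nothing can eliminate or epimerise early, and the cold reaction is quenched at full conversion.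

Step 11
Reactants: 18 (3S,3aR,6S,6aS)-3-ArS-6-ArG-tetrahydro-1H,3H-furo[3,4-c]furan-1-one
Product: 19 (3S,3aR,6S,6aS)-3-(4-hydroxy-3,5-dimethoxyphenyl)-6-(4-hydroxy-3-methoxyphenyl)tetrahydro-1H,3H-furo[3,4-c]furan-1-one (CNP0142585.1)
Conditions: H2 (1 atm), 10% Pd/C, EtOAc, rt, stopped at full conversion
Reagents that add atoms: none
Why: Heterogeneous hydrogenolysis, in which the two primary ArO–CH2Ph bonds are cleaved much faster than the secondary ring-held C7–O and C7'–O bonds in neutral EtOAc at 1 atm, so stopping after two equivalents of hydrogen should leave the bicycle and its four stereocentres intact.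

**Compound list**

1 | syringaldehyde | COc1cc(C=O)cc(OC)c1O | starting material
2 | 4-(benzyloxy)-3,5-dimethoxybenzaldehyde | COc1cc(C=O)cc(OC)c1OCc1ccccc1 | intermediate
3 | 2-[2-ArS-ethenyl]-1,3-dioxolane (E/Z mixture, not isolated) | COc1cc(C=CC2OCCO2)cc(OC)c1OCc1ccccc1 | intermediate
4 | (E)-3-ArS-prop-2-enal | COc1cc(/C=C/C=O)cc(OC)c1OCc1ccccc1 | intermediate
5 | di-tert-butyl malonate | CC(C)(C)OC(=O)CC(=O)OC(C)(C)C | starting material
6 | di-tert-butyl 2-bromomalonate | CC(C)(C)OC(=O)C(Br)C(=O)OC(C)(C)C | intermediate
7 | di-tert-butyl (2S,3R)-2-ArS-3-formylcyclopropane-1,1-dicarboxylate | O=C[C@@H]1[C@@H](c2cc(OC)c(OCc3ccccc3)c(OC)c2)C1(C(=O)OC(C)(C)C)C(=O)OC(C)(C)C | intermediate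
8 | di-tert-butyl (2S,3R)-2-ArS-3-(hydroxymethyl)cyclopropane-1,1-dicarboxylate | OC[C@@H]1[C@@H](c2cc(OC)c(OCc3ccccc3)c(OC)c2)C1(C(=O)OC(C)(C)C)C(=O)OC(C)(C)C | intermediate
9 | tert-butyl (1R,5R,6S)-6-ArS-2-oxo-3-oxabicyclo[3.1.0]hexane-1-carboxylate | O=C1OC[C@@H]2[C@@H](c3cc(OC)c(OCc4ccccc4)c(OC)c3)[C@]12C(=O)OC(C)(C)C | intermediate
10 | tert-butyl (1R,5R,6S)-6-ArS-2-hydroxy-3-oxabicyclo[3.1.0]hexane-1-carboxylate (anomers) | OC1OC[C@@H]2[C@@H](c3cc(OC)c(OCc4ccccc4)c(OC)c3)[C@]12C(=O)OC(C)(C)C | intermediate
11 | 4-bromo-2-methoxyphenol | COc1cc(Br)ccc1O | starting material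
12 | 1-(benzyloxy)-4-bromo-2-methoxybenzene | COc1cc(Br)ccc1OCc1ccccc1 | intermediate
13 | [4-(benzyloxy)-3-methoxyphenyl]magnesium bromide (not isolated) | COc1cc([Mg]Br)ccc1OCc1ccccc1 | intermediate
14 | tert-butyl (1R,2S,3R)-2-ArS-1-formyl-3-(hydroxymethyl)cyclopropane-1-carboxylate (open form of 10, present as its magnesium alkoxide, not isolated) | OC[C@@H]1[C@@H](c2cc(OC)c(OCc3ccccc3)c(OC)c2)[C@@]1(C=O)C(=O)OC(C)(C)C | intermediate
15 | tert-butyl (1R,2S,3R)-2-ArS-1-[ArG(hydroxy)methyl]-3-(hydroxymethyl)cyclopropane-1-carboxylate (carbinol epimers; carbinol arm cis to CH2OH, ester cis to ArS) | OC[C@@H]1[C@@H](c2cc(OC)c(OCc3ccccc3)c(OC)c2)[C@@]1(C(O)c2ccc(OCc3ccccc3)c(OC)c2)C(=O)OC(C)(C)C | intermediate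
16 | tert-butyl (1R,2R,5R,6S)-2-ArG-6-ArS-3-oxabicyclo[3.1.0]hexane-1-carboxylate (ArG trans to the cyclopropane CH, not isolated) | COc1cc([C@H]2OC[C@@H]3[C@@H](c4cc(OC)c(OCc5ccccc5)c(OC)c4)[C@]23C(=O)OC(C)(C)C)ccc1OCc1ccccc1 | intermediate
17 | (3E,4R,5S)-3-(ArG-methylidene)-5-ArS-4-(hydroxymethyl)oxolan-2-one (not isolated) | OC[C@@H]1[C@@H](c2cc(OC)c(OCc3ccccc3)c(OC)c2)OC(=O)/C1=C/c1ccc(OCc2ccccc2)c(OC)c1 | intermediate
18 | (3S,3aR,6S,6aS)-3-ArS-6-ArG-tetrahydro-1H,3H-furo[3,4-c]furan-1-one | COc1cc([C@H]2OC[C@H]3[C@@H]2C(=O)O[C@@H]3c2cc(OC)c(OCc4ccccc4)c(OC)c2)ccc1OCc1ccccc1 | intermediate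
19 | (3S,3aR,6S,6aS)-3-(4-hydroxy-3,5-dimethoxyphenyl)-6-(4-hydroxy-3-methoxyphenyl)tetrahydro-1H,3H-furo[3,4-c]furan-1-one | COc1cc([C@H]2OC[C@H]3[C@@H]2C(=O)O[C@@H]3c2cc(OC)c(O)c(OC)c2)ccc1O | target

**Step count**

Total step count: 11.
Longest linear sequence: 9 steps (1, 2, 4, 5, 6, 7, 9, 10, 11) from syringaldehyde.

**Steps most likely to fail**

**1. Step 10 (the proposed new method).**
- The cation relay may stop after the lactone has closed. This happens if isobutene is lost before the hydroxyl reaches C7, because the remaining 5-endo addition to the conjugated system is slow and close to thermoneutral.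
- Ar1 may attack C7' in a Friedel–Crafts ring closure.
- Longer acid contact may scramble the benzylic centres.

The fallback uses known reactions only, builds the rings one at a time and brings in Ar1 only after the O–C7' bond exists. It sets out from alcohol 8. Silylation (TBDPSCl, imidazole, DMF) gives the tert-butyldiphenylsilyl ether F1. TFA in CH2Cl2 cleaves both tert-butyl esters and expands the doubly activated aryl cyclopropane, the known acid ring expansion of 2-arylcyclopropane-1,1-dicarboxylates, to the trans lactone acid F2. This loses CO2 in hot toluene to give the trans-4,5-disubstituted lactone F3. LDA and commercial 4-benzyloxy-3-methoxybenzaldehyde at −78 °C give the aldol F4. MsCl/Et3N converts it into the mesylate F5, and DBU eliminates this to the E-arylidene lactone silyl ether F6. TBAF/AcOH then frees 17, which is isolated here. The oxolane is closed by electrophile-induced 5-endo selenoetherification (N-(phenylseleno)phthalimide, cat. CSA, CH2Cl2). Anti addition to the E-alkene, with oxygen delivered from the tether face, should give the bridgehead selenide F7 with ArG exo. Bu3SnH/AIBN in toluene then replaces selenium by hydrogen on the convex face. The fallback comes back to the route at 18.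

**2. Step 4.**
- The Michael addition may be too slow, since the di-tert-butyl nucleophile is bulky and the iminium ion of the electron-rich enal is a weak acceptor.
- The catalyst may be alkylated by the bromide.
- Retro-Michael opening of the activated cyclopropane may erode the enantiomeric purity.

The fallback replaces the intermolecular organocatalytic ring closure by an intramolecular metal-carbene cyclopropanation. It sets out from enal 4. NaBH4/CeCl3 gives the cinnamyl alcohol F8. DCC/DMAP coupling with 3-tert-butoxy-3-oxopropanoic acid gives the mixed malonate F9. Diazo transfer (p-ABSA, Et3N, MeCN) gives the diazomalonate F10. A chiral Co(II)–porphyrin or Ru(II)–Pheox catalyst, with its enantiomer chosen by correlation, then closes the cyclopropane and the lactone at once. The E-alkene geometry is transferred, so the aryl group ends up trans to CH2O and cis to the ester. The fallback comes back to the route at 9 and makes steps 3 to 6 unnecessary.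

**3. Step 9.**
- The magnesium lactolate may open too slowly.
- The magnesium salts may open the doubly activated cyclopropane of the open form by Lewis acid activation.
- Homoconjugate attack of the aryl metal on the ring may compete with carbonyl addition.
- Any over-reduction in step 7 also starves this step.

The fallback inverts the order of C–C bond formation and reduction. It sets out from lactone 9. Bromine–lithium exchange on 12 (n-BuLi, THF, −78 °C) gives the aryllithium F11. One equivalent of it is added to 9 at −78 °C, where the tetrahedral adduct persists until work-up and should give the hydroxy ketone F12. NaBH4/CeCl3 in MeOH at −40 °C then reduces the ketone, and either epimer serves. The fallback comes back to the route at 15, and step 7 is no longer needed.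

Further compounds
F1 | step 10 | di-tert-butyl (2S,3R)-2-ArS-3-[(tert-butyldiphenylsilyloxy)methyl]cyclopropane-1,1-dicarboxylate | CC(C)(C)[Si](c1ccccc1)(c1ccccc1)OC[C@@H]1[C@@H](c2cc(OC)c(OCc3ccccc3)c(OC)c2)C1(C(=O)OC(C)(C)C)C(=O)OC(C)(C)C
F2 | step 10 | (4R,5S)-5-ArS-4-[(tert-butyldiphenylsilyloxy)methyl]-2-oxooxolane-3-carboxylic acid (C3 epimers) | CC(C)(C)[Si](c1ccccc1)(c1ccccc1)OC[C@@H]1[C@@H](c2cc(OC)c(OCc3ccccc3)c(OC)c2)OC(=O)C1C(=O)O
F3 | step 10 | (4R,5S)-5-ArS-4-[(tert-butyldiphenylsilyloxy)methyl]oxolan-2-one | CC(C)(C)[Si](c1ccccc1)(c1ccccc1)OC[C@@H]1[C@@H](c2cc(OC)c(OCc3ccccc3)c(OC)c2)OC(=O)C1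
F4 | step 10 | (3R,4R,5S)-3-[ArG(hydroxy)methyl]-5-ArS-4-[(tert-butyldiphenylsilyloxy)methyl]oxolan-2-one (carbinol epimers) | CC(C)(C)[Si](c1ccccc1)(c1ccccc1)OC[C@@H]1[C@@H](c2cc(OC)c(OCc3ccccc3)c(OC)c2)OC(=O)[C@H]1C(O)c1ccc(OCc2ccccc2)c(OC)c1
F5 | step 10 | methanesulfonate of F4 | CC(C)(C)[Si](c1ccccc1)(c1ccccc1)OC[C@@H]1[C@@H](c2cc(OC)c(OCc3ccccc3)c(OC)c2)OC(=O)[C@H]1C(OS(C)(=O)=O)c1ccc(OCc2ccccc2)c(OC)c1
F6 | step 10 | (3E,4R,5S)-3-(ArG-methylidene)-5-ArS-4-[(tert-butyldiphenylsilyloxy)methyl]oxolan-2-one | CC(C)(C)[Si](c1ccccc1)(c1ccccc1)OC[C@@H]1[C@@H](c2cc(OC)c(OCc3ccccc3)c(OC)c2)OC(=O)/C1=C/c1ccc(OCc2ccccc2)c(OC)c1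
F7 | step 10 | 6a-(phenylselanyl) derivative of 18 (selenium on the convex face) | COc1cc([C@H]2OC[C@H]3[C@]2([Se]c5ccccc5)C(=O)O[C@@H]3c2cc(OC)c(OCc4ccccc4)c(OC)c2)ccc1OCc1ccccc1
F8 | step 4 | (E)-3-ArS-prop-2-en-1-ol | COc1cc(/C=C/CO)cc(OC)c1OCc1ccccc1
F9 | step 4 | tert-butyl (E)-3-ArS-prop-2-enyl malonate | COc1cc(/C=C/COC(=O)CC(=O)OC(C)(C)C)cc(OC)c1OCc1ccccc1
F10 | step 4 | tert-butyl (E)-3-ArS-prop-2-enyl 2-diazomalonate | COc1cc(/C=C/COC(=O)C(=[N+]=[N-])C(=O)OC(C)(C)C)cc(OC)c1OCc1ccccc1
F11 | step 9 | [4-(benzyloxy)-3-methoxyphenyl]lithium | COc1cc([Li])ccc1OCc1ccccc1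
F12 | step 9 | tert-butyl (1R,2S,3R)-1-(ArG-carbonyl)-2-ArS-3-(hydroxymethyl)cyclopropane-1-carboxylate | OC[C@@H]1[C@@H](c2cc(OC)c(OCc3ccccc3)c(OC)c2)[C@@]1(C(=O)c2ccc(OCc3ccccc3)c(OC)c2)C(=O)OC(C)(C)C
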